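## Structural features

The target is a 5-hydroxy-7-methoxy-4H-chromen-4-one: ring A is the benzenoid ring, ring C the γ-pyrone (O1, C2, C3, C4, C4a, C8a). At C2 it carries a nine-carbon chain, numbered C1' to C9' from the ring outwards. C1' is a methylene, C2' a secondary carbinol of (R) configuration and the only stereocentre, C3' to C6' an unfunctionalised tetramethylene, and C7'=C8'–C9' an (E)-α,β-unsaturated carboxylic acid. The 5-hydroxyl is chelated to the C4 carbonyl and the 7-oxygen is methylated, which matches the oxygenation pattern of a commercial acetophenone.

The fragile points are three. The C2' hydroxyl is β to C2 of the pyrone (a vinylogous aldol), so strong base or hot acid can dehydrate it across C1'–C2'. The enoic acid is a Michael acceptor that excludes hydride, hydrogenation and hard nucleophiles late in the route. The pyrone itself opens with hydroxide.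

There are no neighbouring stereocentres, so the difficulty is not diastereocontrol. It lies in securing one isolated stereocentre in high enantiomeric purity and in joining the blocks across a chain segment that has no polar handle. The key step exploits exactly that segment: the C3'–C4' bond lies between two primary sp3 carbons, each of which can be traced back to a CH2–CO2H terminus, so two carboxylic acids can be united there by anodic decarboxylation.

## Logic of the disconnections

12 to 11. The O1–C2 bond of ring C is cut together with the three acid-labile groups (silyl ether on the C2' oxygen, methoxymethyl ether on the C5 oxygen, tert-butyl ester at C9'). One acid treatment then closes the ring and unmasks everything, so no separate deprotection steps are needed. The forward step demands that the free phenol adds to the chain carbonyl before the C2' oxygen is unmasked, and that the acid is mild enough not to dehydrate across C1'–C2'.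

11 to 10. The C2–C3 bond (chain carbonyl carbon to the former acetyl methyl carbon) is cut and replaced by the aryl ester O–C bond of 10. The carbon–carbon bond is then formed intramolecularly through a six-membered transition state instead of by an intermolecular ketone-enolate acylation. The forward step demands that the ketone enolate forms and reacts faster than the ester α-position, which carries a β-silyloxy group, and faster than the γ-position of the enoate.

10 to 7 and 9, and 9 to 8. The aryl ester C–O bond is cut, giving a carboxylic acid and a phenol of similar size. One of the two equivalent phenols of 8 has to be masked first (O–CH2 bond of the acetal cut) by a group that falls in the final acid step, so the protection costs one step and no separate deprotection. The demand is mono-selectivity on a symmetrical diphenol.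

7 to 6. The methyl ester O–C bond is cut. The demand on the forward step is chemoselective saponification of the methyl ester next to a tert-butyl enoate, without β-elimination of the silyloxy group.

6 to 2 and 5. The C3'–C4' bond (C6–C7 of 6) is cut homolytically and each radical is traced back to a carboxylic acid. This splits the chain into a chiral four-carbon piece that holds C2, C1', C2', C3' and an achiral six-carbon piece that holds C4' to C9' with the (E)-enoate in place. All oxidation levels are then correct and no redox adjustment is needed afterwards. The forward step demands cross-coupling over homo-coupling and a radical rather than a cationic course at the anode.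

2 to 1. The ester C–O bond is cut, leading back to a prochiral cyclic anhydride. The stereocentre is created by choosing one of two enantiotopic carbonyl groups, without making or breaking a bond at C2'. The demand is high enantioselectivity in the ring opening.

5 to 3 and 4. The C7'=C8' double bond is cut by retro-cross-metathesis into two commercial alkenes. The demand is (E) selectivity and tolerance of a free carboxylic acid.

## Other disconnections considered

Alternative 1: The cut is the C2'–O bond, made by oxygen insertion. C2' to C7' would come from a six-membered carbocycle, and C1' plus pyrone carbons C2 and C3 from a propargyl group.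

- Forward key step: a Baeyer–Villiger monooxygenase of the cyclohexanone-monooxygenase family would oxidise one enantiomer of racemic 2-(prop-2-yn-1-yl)cyclohexan-1-one A1 with air and a recycled nicotinamide cofactor. The more substituted carbon migrates with retention, which would give (7R)-7-(prop-2-yn-1-yl)oxepan-2-one A2.
- In its favour: A1 is a one-step compound, the oxidant is air, and no metal or protecting group is involved. The stereocentre, the C2' oxygen and the carboxyl oxidation level at C7' all come out of one step.
- Against it here: the step is a kinetic resolution, so at most half of A1 is usable unless the ketone racemises under the reaction conditions. The enantiopreference of a given enzyme for a propargyl substituent cannot be predicted and would need screening. A2 is also far from 12: it needs ring opening, silylation, reduction to the C7' aldehyde, Wittig homologation to the (E)-enoate, and then construction of ring C from the alkyne (acylation to an aryl ynone and 6-endo closure, with the two phenols of ring A differentiated).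
- Comparison: on structure the alternative is the better plan in one respect, since it creates the stereocentre catalytically in its key step, whereas the chosen plan brings it in by an earlier desymmetrisation. On mechanism it is at least the equal, because the migration step is more predictable in regio- and stereochemistry than a statistical radical coupling. On step economy the chosen plan is ahead: 6 already holds C2 and the whole chain at the right oxidation levels and is four steps from 12, while A2 would need roughly twice as many plus a separate aryl building block.

Alternative 2: The cut is the C4a–C5 bond of ring A. The benzenoid ring is built last, from a preformed γ-pyrone.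

- Forward key step: base would deprotonate the methylene between the pyrone and the methoxy-enoate of methyl (2E)-4-{6-[(2R)-2-(tert-butyldimethylsilyloxy)oct-7-en-1-yl]-4-oxo-4H-pyran-2-yl}-3-methoxybut-2-enoate A3. The ring carbon of the resulting dienolate would attack the ester carbonyl; loss of methanol and tautomerisation would give 2-[(2R)-2-(tert-butyldimethylsilyloxy)oct-7-en-1-yl]-5-hydroxy-7-methoxy-4H-chromen-4-one A4.
- In its favour: the 5-hydroxy/7-methoxy pattern arises automatically (methoxyl from the enol ether, hydroxyl from the ester carbon), so no phenol protecting group is needed. On this point it is better than the chosen plan. The (E)-enol ether, the stable isomer, also places the ester on the correct side for closure.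
- Against it here: A3 is more complex than any intermediate of the chosen plan and needs its own poly-β-carbonyl assembly with the chiral chain already attached. The base can also deprotonate C1' on the other side of the pyrone, and that carbanion sits β to the silyloxy group and can expel it, destroying the stereocentre. After A4, cross-metathesis with 4 and two deprotections still remain.
- Comparison: on mechanism the alternative is the equal or the better, as purely polar enolate chemistry without an electrode. The chosen plan faces a related elimination hazard in its acyl shift, though there the acidic sites are better differentiated. On structure and step economy the chosen plan is ahead, because ring A is bought with the correct substitution and the chain is assembled in one convergent step.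

Alternative 3: The cut is the C2–C1' bond, the junction of ring and chain.

- Forward key step: the primary radical from tert-butyl{[(2R)-1-iodooct-7-en-2-yl]oxy}dimethylsilane A6, generated with a silyl hydride chain carrier and an initiator, would add to C2 of 7-methoxy-5-(methoxymethoxy)-2-(methylsulfonyl)-4H-chromen-4-one A5. The C3 radical would then expel the methanesulfonyl radical to give 2-[(2R)-2-(tert-butyldimethylsilyloxy)oct-7-en-1-yl]-7-methoxy-5-(methoxymethoxy)-4H-chromen-4-one A7.
- In its favour: it is the most convergent of the plans, joining a finished ring system and a finished chain in one step. The polarity is matched (nucleophilic alkyl radical, electron-poor C2). Only one radical partner is present, so no statistical homodimers arise; on cross-selectivity it is better than the chosen plan. The stereocentre sits next to the radical carbon in both plans and is equally safe.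
- Against it here: A5 needs several steps of its own (thioether-substituted chromone, oxidation, phenol protection), and A6 needs several more from a chiral epoxide. The alkyl radical can be reduced by the hydride donor before it adds, and the silyl radical can add to the terminal alkene. Alkyl-radical ipso-substitution at a 2-sulfonylchromone is itself an extrapolation, so the two plans are equal on weakness of precedent. After A7, cross-metathesis with 4 and removal of three protecting groups remain.
- Comparison: on structure it is the equal (late ring–chain union in both). On mechanism it trades the statistical problem of the anodic coupling for chain-transfer problems. On step economy the chosen plan is clearly shorter.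

Key step: step 3

Assumption: the quinine-derived catalyst (DHQ)2AQN is taken to deliver the (R) half-ester 2; if the sense of induction proved opposite, the quinidine-derived pseudoenantiomer (DHQD)2AQN would be used with no other change.

## Route

Step 1
Reactants: 1 3-(tert-butyldimethylsilyloxy)glutaric anhydride
Product: 2 (3R)-3-(tert-butyldimethylsilyloxy)pentanedioic acid 1-methyl ester
Conditions: MeOH (10 equiv), (DHQ)2AQN [hydroquinine anthraquinone-1,4-diyl diether] (0.1–0.3 equiv), Et2O, −40 °C; acid wash to recover the catalyst
Reagents that add atoms: methanol, CO
Why: Cinchona-alkaloid-catalysed alcoholysis of a prochiral cyclic anhydride: the quinuclidine nitrogen acts as a general base for methanol, which attacks one of the two enantiotopic carbonyl groups, so the future C2' becomes a stereocentre without any bond to it being made or broken. The enantiomeric purity can be raised, if needed, by crystallising an amine salt of 2.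

Step 2
Reactants: 3 hex-5-enoic acid; 4 tert-butyl acrylate (3 equiv)
Product: 5 (5E)-7-(tert-butoxy)-7-oxohept-5-enoic acid
Conditions: second-generation Hoveyda–Grubbs catalyst (2 mol%), CH2Cl2, 40 °C
Reagents that add atoms: none
Why: Olefin cross-metathesis between a terminal alkene that dimerises readily and an acrylate that does not is selective for the cross-product and gives the (E)-enoate under thermodynamic control. Ruthenium carbenes of this type tolerate the free carboxylic acid.

Step 3
Reactants: 2 (3R)-3-(tert-butyldimethylsilyloxy)pentanedioic acid 1-methyl ester; 5 (5E)-7-(tert-butoxy)-7-oxohept-5-enoic acid (4 equiv)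
Product: 6 1-tert-butyl 10-methyl (2E,8R)-8-(tert-butyldimethylsilyloxy)dec-2-enedioate
Conditions: undivided cell, Pt anode and Pt cathode, MeOH, KOH (0.05 equiv per CO2H), constant current 0.3–0.5 A cm−2, 30–40 °C, stopped at pH ca. 7–8; NaHCO3 wash, chromatography
Reagents that add atoms: none
Why: Mixed Kolbe electrolysis: each carboxylate gives up one electron at the platinum anode and loses CO2, and the primary radicals MeO2C–CH2–CH(OSiR3)–CH2• and •CH2CH2CH2–CH=CH–CO2tBu combine in the dense radical layer at the electrode to form the C3'–C4' bond (C6–C7 of 6), while the carboxyl protons are reduced to hydrogen at the cathode. The closest known reaction type is the crossed Kolbe coupling of a half-ester or a β-oxygenated acid with a second, cheaper acid taken in excess. No ring is closed and no stereocentre is created; the existing one is the carbon next to the radical centre, never becomes planar, and is carried over unchanged. A radical rather than cationic course is needed: neither radical has an α-heteroatom or branching, the β-silyloxy group is inductively destabilising for a cation, and smooth platinum, high current density and a weakly acidic, only slightly neutralised methanol solution all favour coupling. Cross-coupling has to beat the two homo-couplings, which is statistical; the four-fold excess of 5 should channel most of the radical from 2 into 6, and the two symmetrical dimers carry zero and two silyl ethers, so they should separate from 6 on silica. The enoate must stay passive: it is too electron-poor to be oxidised at this potential, its only intramolecular closures (4-exo, 5-endo) are slow, and bimolecular addition to a β-substituted enoate is slow against radical–radical combination at the surface. The silyl ether and both esters are stable in this medium, and stopping before the solution turns basic avoids methoxide addition to the enoate.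

Step 4
Reactants: 6 1-tert-butyl 10-methyl (2E,8R)-8-(tert-butyldimethylsilyloxy)dec-2-enedioate
Product: 7 (3R,8E)-10-(tert-butoxy)-3-(tert-butyldimethylsilyloxy)-10-oxodec-8-enoic acid
Conditions: LiOH·H2O (1.5 equiv), THF/H2O (3:1), 0 °C to rt; cold dilute HCl to pH 4
Reagents that add atoms: lithium hydroxide, [Li+].[OH-]
Why: Saponification by acyl–oxygen cleavage is much faster at the unhindered methyl ester than at the shielded, conjugated tert-butyl ester. At 0 °C with a small excess of hydroxide the β-silyloxy group should not be eliminated and the enoate should not be attacked; the stereocentre is not involved.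

Step 5
Reactants: 8 2',6'-dihydroxy-4'-methoxyacetophenone
Product: 9 1-[2-hydroxy-4-methoxy-6-(methoxymethoxy)phenyl]ethan-1-one
Conditions: MOMCl (1.05 equiv), iPr2NEt (1.5 equiv), CH2Cl2, 0 °C to rt
Reagents that add atoms: chloromethyl methyl ether, COCCl
Why: O-alkylation of a phenol with an α-chloro ether; 8 is symmetrical, and after the first etherification the remaining phenol is locked in a strong hydrogen bond to the ketone and is far less nucleophilic, so one equivalent of the chloride should stop at the mono-ether.

Step 6
Reactants: 7 (3R,8E)-10-(tert-butoxy)-3-(tert-butyldimethylsilyloxy)-10-oxodec-8-enoic acid; 9 1-[2-hydroxy-4-methoxy-6-(methoxymethoxy)phenyl]ethan-1-one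
Product: 10 1-tert-butyl 10-[2-acetyl-5-methoxy-3-(methoxymethoxy)phenyl] (2E,8R)-8-(tert-butyldimethylsilyloxy)dec-2-enedioate
Conditions: EDC·HCl (1.3 equiv), DMAP (0.3 equiv), CH2Cl2, 0 °C to rt
Reagents that add atoms: none
Why: Steglich esterification: the carbodiimide activates the acid and DMAP transfers the acyl group to the chelated phenol under near-neutral conditions that leave the silyl ether, the tert-butyl ester, the acetal and the stereocentre untouched.

Step 7
Reactants: 10 1-tert-butyl 10-[2-acetyl-5-methoxy-3-(methoxymethoxy)phenyl] (2E,8R)-8-(tert-butyldimethylsilyloxy)dec-2-enedioate
Product: 11 tert-butyl (2E,8R)-8-(tert-butyldimethylsilyloxy)-12-[2-hydroxy-4-methoxy-6-(methoxymethoxy)phenyl]-10,12-dioxododec-2-enoate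
Conditions: LiHMDS (2.5 equiv), THF, −78 to −20 °C; AcOH quench
Reagents that add atoms: none
Why: Baker–Venkataraman rearrangement: the lithium enolate of the methyl ketone attacks the neighbouring aryl ester carbonyl through a six-membered transition state, and the acyl group moves from oxygen to carbon, forming the future C2–C3 bond. The product is held as the phenoxide–diketonate, which drives the shift, and the low temperature should keep the ester α-position and the enoate γ-position from reacting.

Step 8
Reactants: 11 tert-butyl (2E,8R)-8-(tert-butyldimethylsilyloxy)-12-[2-hydroxy-4-methoxy-6-(methoxymethoxy)phenyl]-10,12-dioxododec-2-enoate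
Product: 12 (2E,8R)-8-hydroxy-9-(5-hydroxy-7-methoxy-4-oxo-4H-chromen-2-yl)non-2-enoic acid (Penithochromone T)
Conditions: TFA/CH2Cl2 (1:1), 0 °C to rt; then H2O (10 vol%), rt; evaporation; NaHCO3 (aq)/MeOH, then pH 3
Reagents that add atoms: none
Why: Acid-catalysed cyclodehydration of the ortho-hydroxyaryl 1,3-diketone (phenol adds to the chain carbonyl, water is lost) should close ring C first, since it is faster than acidolysis of a secondary silyl ether. The same acid cleaves the tert-butyl ester by alkyl–oxygen fission and the methoxymethyl ether, and the added water completes desilylation and traps the cations. None of these events touches the C2'–O bond, so the (R) configuration is kept; any trifluoroacetate on the C2' oxygen is removed in the bicarbonate/methanol work-up.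

## Compound list

1 | 3-(tert-butyldimethylsilyloxy)glutaric anhydride | CC(C)(C)[Si](C)(C)OC1CC(=O)OC(=O)C1 | starting material
2 | (3R)-3-(tert-butyldimethylsilyloxy)pentanedioic acid 1-methyl ester | COC(=O)C[C@H](O[Si](C)(C)C(C)(C)C)CC(=O)O | intermediate
3 | hex-5-enoic acid | C=CCCCC(=O)O | starting material
4 | tert-butyl acrylate | C=CC(=O)OC(C)(C)C | starting material
5 | (5E)-7-(tert-butoxy)-7-oxohept-5-enoic acid | OC(=O)CCC/C=C/C(=O)OC(C)(C)C | intermediate
6 | 1-tert-butyl 10-methyl (2E,8R)-8-(tert-butyldimethylsilyloxy)dec-2-enedioate | COC(=O)C[C@H](O[Si](C)(C)C(C)(C)C)CCCC/C=C/C(=O)OC(C)(C)C | intermediate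
7 | (3R,8E)-10-(tert-butoxy)-3-(tert-butyldimethylsilyloxy)-10-oxodec-8-enoic acid | OC(=O)C[C@H](O[Si](C)(C)C(C)(C)C)CCCC/C=C/C(=O)OC(C)(C)C | intermediate
8 | 2',6'-dihydroxy-4'-methoxyacetophenone | CC(=O)c1c(O)cc(OC)cc1O | starting material
9 | 1-[2-hydroxy-4-methoxy-6-(methoxymethoxy)phenyl]ethan-1-one | CC(=O)c1c(O)cc(OC)cc1OCOC | intermediate
10 | 1-tert-butyl 10-[2-acetyl-5-methoxy-3-(methoxymethoxy)phenyl] (2E,8R)-8-(tert-butyldimethylsilyloxy)dec-2-enedioate | CC(=O)c1c(OCOC)cc(OC)cc1OC(=O)C[C@H](O[Si](C)(C)C(C)(C)C)CCCC/C=C/C(=O)OC(C)(C)C | intermediate
11 | tert-butyl (2E,8R)-8-(tert-butyldimethylsilyloxy)-12-[2-hydroxy-4-methoxy-6-(methoxymethoxy)phenyl]-10,12-dioxododec-2-enoate | COCOc1cc(OC)cc(O)c1C(=O)CC(=O)C[C@H](O[Si](C)(C)C(C)(C)C)CCCC/C=C/C(=O)OC(C)(C)C | intermediate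
12 | (2E,8R)-8-hydroxy-9-(5-hydroxy-7-methoxy-4-oxo-4H-chromen-2-yl)non-2-enoic acid (Penithochromone T) | COc1cc(O)c2c(=O)cc(C[C@H](O)CCCC/C=C/C(=O)O)oc2c1 | target

## Step count and risk

Total step count: 8. Longest linear sequence: 6 steps (step 1 or step 2, then steps 3, 4, 6, 7 and 8); step 5 lies on a one-step side branch.

Step 3 (key step). The most likely failure is a poor share of cross-coupling, because the union is statistical and radical disproportionation, further oxidation to cations, and radical addition to the enoate of the partner used in excess all drain material. An enoate-bearing acid is also beyond the usual substrate range of this electrolysis. The fallback sets out from 2 and returns at 6 using two-electron chemistry, keeping the carboxyl carbon of 2 as C4'. Chemoselective reduction of the free acid with BH3·SMe2 in THF at 0 °C should give methyl (3R)-3-(tert-butyldimethylsilyloxy)-5-hydroxypentanoate F1. Iodination with I2, PPh3 and imidazole should give methyl (3S)-3-(tert-butyldimethylsilyloxy)-5-iodopentanoate F2; the descriptor changes only because of the priority rules, the spatial arrangement is unchanged. Copper-catalysed alkyl–alkyl coupling with but-3-en-1-ylmagnesium bromide (Li2CuCl4 catalyst, THF/NMP, −20 °C, slow addition so that the ester survives) should give methyl (3R)-3-(tert-butyldimethylsilyloxy)non-8-enoate F3. Cross-metathesis of F3 with 4 under the conditions of step 2 would then deliver 6.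

Step 7. The process to fear is deprotonation at the ester α-carbon instead of the ketone methyl group, followed by β-elimination of the silyloxy group or loss of the aryloxide, which would destroy the stereocentre or the ester. Deconjugation of the enoate by γ-deprotonation is a lesser risk. The fallback avoids strong base by intermolecular soft-enolisation acylation; it sets out from 7 and 8 and returns at 12.
- 8 is fully protected with NaH and excess MOMCl in DMF to give 1-[4-methoxy-2,6-bis(methoxymethoxy)phenyl]ethan-1-one F4.
- 7 is converted with pentafluorophenol and EDC into 1-tert-butyl 10-(pentafluorophenyl) (2E,8R)-8-(tert-butyldimethylsilyloxy)dec-2-enedioate F5.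
- F4 and F5 are combined with MgBr2·OEt2 and iPr2NEt in CH2Cl2, where only the magnesium-chelated ketone is enolised. This should give tert-butyl (2E,8R)-8-(tert-butyldimethylsilyloxy)-12-[4-methoxy-2,6-bis(methoxymethoxy)phenyl]-10,12-dioxododec-2-enoate F6.
- The acid treatment of step 8 would convert F6 directly into 12.

Step 8. Three things can go wrong: loss of the silyl group before ring C has closed, which would allow the C2' oxygen to cyclise onto the aryl ketone; acid-induced dehydration across C1'–C2' or persistent trifluoroacetylation of the free alcohol; and alkylation of the electron-rich ring A by the tert-butyl or methoxymethyl cation. The fallback separates the events and changes the last deprotection from acidolysis to fluoride; it sets out from 11 and returns at 12. Brief treatment with anhydrous TFA in CH2Cl2 at 0 °C would close the ring and remove the acetal and the tert-butyl ester while the secondary silyl ether is retained, giving (2E,8R)-8-(tert-butyldimethylsilyloxy)-9-(5-hydroxy-7-methoxy-4-oxo-4H-chromen-2-yl)non-2-enoic acid F7. F7 would be isolated and desilylated with HF·pyridine in THF, so that the free alcohol never meets strong acid or the open diketone.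

Step 4. The risk is base-induced β-elimination of the silyloxy group through the ester enolate, or incomplete discrimination between the two esters. The fallback replaces hydroxide by a neutral deallylation; it sets out from 1 and 5 and returns at 7. Opening of 1 with allyl alcohol under the same cinchona catalysis would give (3R)-3-(tert-butyldimethylsilyloxy)pentanedioic acid 1-(prop-2-en-1-yl) ester F8. Co-electrolysis of F8 with 5 as in step 3 would give 1-tert-butyl 10-(prop-2-en-1-yl) (2E,8R)-8-(tert-butyldimethylsilyloxy)dec-2-enedioate F9. Allyl transfer to morpholine with Pd(PPh3)4 (zerovalent palladium) in THF at rt would then release 7 without any base-sensitive stage.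

## Further compounds

F1 | step 3 | methyl (3R)-3-(tert-butyldimethylsilyloxy)-5-hydroxypentanoate | COC(=O)C[C@H](O[Si](C)(C)C(C)(C)C)CCO
F2 | step 3 | methyl (3S)-3-(tert-butyldimethylsilyloxy)-5-iodopentanoate | COC(=O)C[C@H](O[Si](C)(C)C(C)(C)C)CCI
F3 | step 3 | methyl (3R)-3-(tert-butyldimethylsilyloxy)non-8-enoate | COC(=O)C[C@H](O[Si](C)(C)C(C)(C)C)CCCCC=C
F4 | step 7 | 1-[4-methoxy-2,6-bis(methoxymethoxy)phenyl]ethan-1-one | CC(=O)c1c(OCOC)cc(OC)cc1OCOC
F5 | step 7 | 1-tert-butyl 10-(pentafluorophenyl) (2E,8R)-8-(tert-butyldimethylsilyloxy)dec-2-enedioate | O=C(Oc1c(F)c(F)c(F)c(F)c1F)C[C@H](O[Si](C)(C)C(C)(C)C)CCCC/C=C/C(=O)OC(C)(C)C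
F6 | step 7 | tert-butyl (2E,8R)-8-(tert-butyldimethylsilyloxy)-12-[4-methoxy-2,6-bis(methoxymethoxy)phenyl]-10,12-dioxododec-2-enoate | COCOc1cc(OC)cc(OCOC)c1C(=O)CC(=O)C[C@H](O[Si](C)(C)C(C)(C)C)CCCC/C=C/C(=O)OC(C)(C)C
F7 | step 8 | (2E,8R)-8-(tert-butyldimethylsilyloxy)-9-(5-hydroxy-7-methoxy-4-oxo-4H-chromen-2-yl)non-2-enoic acid | COc1cc(O)c2c(=O)cc(C[C@H](O[Si](C)(C)C(C)(C)C)CCCC/C=C/C(=O)O)oc2c1
F8 | step 4 | (3R)-3-(tert-butyldimethylsilyloxy)pentanedioic acid 1-(prop-2-en-1-yl) ester | C=CCOC(=O)C[C@H](O[Si](C)(C)C(C)(C)C)CC(=O)O
F9 | step 4 | 1-tert-butyl 10-(prop-2-en-1-yl) (2E,8R)-8-(tert-butyldimethylsilyloxy)dec-2-enedioate | C=CCOC(=O)C[C@H](O[Si](C)(C)C(C)(C)C)CCCC/C=C/C(=O)OC(C)(C)C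
A1 | alternative 1 | 2-(prop-2-yn-1-yl)cyclohexan-1-one (racemic) | C#CCC1CCCCC1=O
A2 | alternative 1 | (7R)-7-(prop-2-yn-1-yl)oxepan-2-one | C#CC[C@H]1CCCCC(=O)O1
A3 | alternative 2 | methyl (2E)-4-{6-[(2R)-2-(tert-butyldimethylsilyloxy)oct-7-en-1-yl]-4-oxo-4H-pyran-2-yl}-3-methoxybut-2-enoate | COC(=O)/C=C(/OC)Cc1cc(=O)cc(C[C@H](O[Si](C)(C)C(C)(C)C)CCCCC=C)o1
A4 | alternative 2 | 2-[(2R)-2-(tert-butyldimethylsilyloxy)oct-7-en-1-yl]-5-hydroxy-7-methoxy-4H-chromen-4-one | COc1cc(O)c2c(=O)cc(C[C@H](O[Si](C)(C)C(C)(C)C)CCCCC=C)oc2c1
A5 | alternative 3 | 7-methoxy-5-(methoxymethoxy)-2-(methylsulfonyl)-4H-chromen-4-one | COCOc1cc(OC)cc2oc(S(C)(=O)=O)cc(=O)c12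
A6 | alternative 3 | tert-butyl{[(2R)-1-iodooct-7-en-2-yl]oxy}dimethylsilane | IC[C@H](O[Si](C)(C)C(C)(C)C)CCCCC=C
A7 | alternative 3 | 2-[(2R)-2-(tert-butyldimethylsilyloxy)oct-7-en-1-yl]-7-methoxy-5-(methoxymethoxy)-4H-chromen-4-one | COc1cc(OCOC)c2c(=O)cc(C[C@H](O[Si](C)(C)C(C)(C)C)CCCCC=C)oc2c1
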